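**Retrosynthetic overview**
1. Numbering: C1 quaternary ring-fusion carbon (CH3), C2/C3 CH2, C4 carbinol carbon (iPr), C5 ring-fusion CH, C6 CH–O-anisoyl, C7=C8(CH3), C9 C=O, C10 CH2. The cyclopentane is C1–C5 and the cycloheptenone is C1, C5–C10.
2. Feature on which the strategy rests: the adjacent stereocentres C1, C5 and C6 correspond to the β-carbon, the α-carbon and the exocyclic aldol carbinol of a cyclopentenone whose carbonyl is C4.
3. Late disconnections: C9 ketone ⇒ C9 carbinol; C8–C9 (Nozaki–Hiyama–Kishi) opens the seven-membered ring to a C8 (Z)-iodoalkene and a C9 aldehyde; C6 ester; C8–I ⇒ C7≡C8 alkyne; C4–isopropyl ⇒ C4 ketone.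
4. Key disconnection: C1–CH3 and C5–C6 are formed together from 3-(1,3-dioxolan-2-ylmethyl)cyclopent-2-en-1-one, trimethylaluminium and but-2-ynal.
5. Ring order: the five-membered ring is present in the starting cyclopentenone, and the seven-membered ring is closed second, in step 10.

Key step: step 3

Assumption: the sense of induction of the NHC–copper catalyst is taken over from simpler 3-alkylcyclopentenones, and the ligand antipode that places methyl on the Si face of C1 is used (both antipodes derive from commercial 1,2-diphenylethylenediamine).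

**Step 1**
Reactants: 1 3-ethoxycyclopent-2-en-1-one; 2 (1,3-dioxolan-2-ylmethyl)magnesium bromide
Product: 4 3-(1,3-dioxolan-2-ylmethyl)cyclopent-2-en-1-one, via tertiary allylic alcohol 3 (not isolated)
Conditions: 2 (0.5 M in THF, 1.3 equiv), THF, 0 °C → rt; then 1 M aq HCl, 0 °C, 15 min
Reagents that add atoms: (1,3-dioxolan-2-ylmethyl)magnesium bromide 2, Br[Mg]CC1OCCO1; water, O
Why: 1,2-addition of the Grignard reagent to the vinylogous ester, followed by acid hydrolysis and dehydration of carbinol 3 (Stork–Danheiser-type carbonyl transposition), should give the β-substituted enone, because the brief cold dilute acid that cleaves the enol ether leaves the aldehyde-derived dioxolane intact, and no stereocentre remains.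

**Step 2**
Reactants: 5 but-2-yn-1-ol
Product: 6 but-2-ynal
Conditions: activated MnO2 (15 equiv), CH2Cl2, rt; filtration through Celite, careful distillation
Reagents that add atoms: none
Why: activated manganese dioxide oxidises propargylic alcohols to ynals without over-oxidation, and filtration followed by distillation should give dry aldehyde fit for the organometallic step.

**Step 3**
Reactants: 4 3-(1,3-dioxolan-2-ylmethyl)cyclopent-2-en-1-one; 7 trimethylaluminium; 6 but-2-ynal
Product: 9 (2S,3R)-3-(1,3-dioxolan-2-ylmethyl)-2-[(1R)-1-hydroxybut-2-yn-1-yl]-3-methylcyclopentan-1-one, via dimethylaluminium enolate 8 (not isolated)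
Conditions: Cu(OTf)2 (5 mol %), chiral sulfonate-bearing bidentate NHC–Ag(I) complex from 1,2-diphenylethylenediamine (2.5 mol %), 7 (1.3 equiv), THF, −78 °C; then 6 (3 equiv), −78 → −40 °C; cold aq Rochelle salt
Reagents that add atoms: trimethylaluminium 7, C[Al](C)C; but-2-ynal 6, CC#CC=O
Why: Methyl passes from aluminium to the chiral NHC–copper centre, the methylcopper species adds to the aluminium-activated enone at C1 (π-complex, copper(III) β-adduct, reductive elimination), and the regiodefined enolate 8 then binds but-2-ynal at aluminium and attacks it through C5 in a closed six-membered chair (Zimmerman–Traxler) transition state. The closest known reaction type is the copper-catalysed enantioselective conjugate addition of trialkylaluminium reagents to β-substituted cyclopentenones, joined to aldol interception of the metal enolate as in three-component cyclopentenone couplings. No ring is closed in this step. C1 is set by the ligand, which opens the Si face of the β-carbon to methyl and gives (R)-C1; C5 is set by C1, because the aldehyde reaches the enolate on the face of the small methyl group and away from the β-branched dioxolanylmethyl arm, so that C6 and C10 end trans; C6 is set by the ring-locked E geometry of 8, which with the alkynyl group equatorial in the chair leads to the anti aldol, (R) at C6. The step needs 1,4- over 1,2-methyl transfer (copper catalysis at −78 °C), 1,2- over 1,4-attack on the ynal (the aldehyde oxygen is bound to aluminium in the cyclic array) and an enolate that is not outrun by free Me3Al (only a small excess of 7, ynal in excess). The acetal should be inert to Me3Al in THF at this temperature, and the cold near-neutral quench avoids retro-aldol cleavage and dehydration.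

**Step 4**
Reactants: 9 aldol
Product: 10 (2S,3R)-3-(1,3-dioxolan-2-ylmethyl)-3-methyl-2-[(1R)-1-(triethylsilyloxy)but-2-yn-1-yl]cyclopentan-1-one
Conditions: TESCl (1.5 equiv), imidazole (3 equiv), DMF, 0 °C → rt
Reagents that add atoms: chlorotriethylsilane, CC[Si](Cl)(CC)CC
Why: silyl chloride/imidazole silylation of the secondary propargylic alcohol is mild enough to avoid retro-aldol cleavage, β-elimination and C5 epimerisation, and it is preferred to silyl triflate/lutidine, a combination known to cleave aldehyde acetals.

**Step 5**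
Reactants: 10 silyloxy ketone
Product: 11 (1R,2S,3R)-3-(1,3-dioxolan-2-ylmethyl)-3-methyl-1-(propan-2-yl)-2-[(1R)-1-(triethylsilyloxy)but-2-yn-1-yl]cyclopentan-1-ol
Conditions: iPrMgCl (3 equiv), LaCl3·2LiCl (1.5 equiv), THF, −20 → 0 °C; H2O
Reagents that add atoms: isopropylmagnesium chloride, CC(C)[Mg]Cl
Why: the lanthanide-assisted Grignard 1,2-addition suppresses enolisation, loss of the β-silyloxy group and β-hydride reduction, and the nucleophile should reach C4 on the face opposite the adjacent C5 side chain and the C1 methyl group, which places the isopropyl group cis to H5 and the hydroxyl cis to C6, (R) at C4.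

**Step 6**
Reactants: 11 silyl ether
Product: 12 (1R,2S,3R)-3-(1,3-dioxolan-2-ylmethyl)-2-[(1R)-1-hydroxybut-2-yn-1-yl]-3-methyl-1-(propan-2-yl)cyclopentan-1-ol
Conditions: TBAF (1.2 equiv), THF, 0 °C
Reagents that add atoms: none
Why: fluoride-induced desilylation frees the C6 hydroxyl, and 11 no longer holds a carbonyl group or any other base-sensitive function.

**Step 7**
Reactants: 12 propargylic diol
Product: 14 (1R,2S,3R)-3-(1,3-dioxolan-2-ylmethyl)-2-[(1R,2Z)-1-hydroxy-3-iodobut-2-en-1-yl]-3-methyl-1-(propan-2-yl)cyclopentan-1-ol, via cyclic vinylalanate 13 (not isolated)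
Conditions: Red-Al (4 equiv), THF, 0 °C → rt; EtOAc (destroys excess hydride); I2 (5 equiv), THF, −78 → 0 °C; aq Na2S2O3/Rochelle salt
Reagents that add atoms: iodine, II
Why: in the alkoxide-directed trans-hydroalumination of a propargylic alcohol the C6 alkoxyaluminium hydride delivers hydride to C7 and aluminium to C8 within the five-membered ring of 13 (the excess reagent covers the C4 hydroxyl), and iodinolysis with retention should give the iodoalkene with iodine on C8 cis to C6, as the ring closure requires.

**Step 8**
Reactants: 14 iodoalkenyl diol; 15 4-methoxybenzoyl chloride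
Product: 16 (1R,2Z)-1-[(1S,2R,5R)-5-(1,3-dioxolan-2-ylmethyl)-2-hydroxy-5-methyl-2-(propan-2-yl)cyclopentyl]-3-iodobut-2-en-1-yl 4-methoxybenzoate
Conditions: 15 (1.5 equiv), Et3N (3 equiv), DMAP (0.2 equiv), CH2Cl2, 0 °C → rt
Reagents that add atoms: 4-methoxybenzoyl chloride 15, COc1ccc(cc1)C(Cl)=O
Why: DMAP-catalysed acylation should take the secondary allylic C6 hydroxyl and leave the hindered tertiary C4 hydroxyl, and C6 keeps its configuration because the C–O bond is not touched.

**Step 9**
Reactants: 16 acetal
Product: 17 (1R,2Z)-1-[(1S,2R,5R)-2-hydroxy-5-methyl-5-(2-oxoethyl)-2-(propan-2-yl)cyclopentyl]-3-iodobut-2-en-1-yl 4-methoxybenzoate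
Conditions: 1 M aq HCl/THF (1:3), rt, dark
Reagents that add atoms: water, O
Why: acid-catalysed acetal hydrolysis should free the C9 aldehyde cleanly, because the C6 oxygen is blocked as the ester, the C4 hydroxyl lies trans to the C10 arm and cannot form a lactol, and the quaternary C1 rules out β-elimination.

**Step 10**
Reactants: 17 iodoalkenyl aldehyde
Product: 19 (3R,3aS,4S,8aR)-3,7-dihydroxy-6,8a-dimethyl-3-(propan-2-yl)-1,2,3,3a,4,7,8,8a-octahydroazulen-4-yl 4-methoxybenzoate (C9 epimers), via alkenylchromium(III) species 18 (not isolated)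
Conditions: CrCl2 (8 equiv), NiCl2 (2 mol % of Cr), DMSO, 5 mM, rt; H2O
Reagents that add atoms: none
Why: in the intramolecular Nozaki–Hiyama–Kishi reaction nickel inserts into the C8–I bond with retention and hands the alkenyl group to chromium(III) (18), which adds only to the aldehyde in a 7-exo-trig closure of the trans-fused ring while ester and free hydroxyl are tolerated, and the new C9 carbinol centre is irrelevant because it is oxidised in step 11.

**Step 11**
Reactants: 19 allylic alcohol
Product: 20 lancerodiol p-methoxybenzoate, (3R,3aS,4S,8aR)-3-hydroxy-6,8a-dimethyl-7-oxo-3-(propan-2-yl)-1,2,3,3a,4,7,8,8a-octahydroazulen-4-yl 4-methoxybenzoate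
Conditions: Dess–Martin periodinane (1.5 equiv), CH2Cl2, 0 °C → rt
Reagents that add atoms: none
Why: Dess–Martin oxidation converts both C9 epimers of the secondary allylic alcohol into the same enone under near-neutral conditions, which spare the tertiary alcohol and the γ-acyloxy group.

**Compound list**
1 | 3-ethoxycyclopent-2-en-1-one | CCOC1=CC(=O)CC1 | starting material
2 | (1,3-dioxolan-2-ylmethyl)magnesium bromide | Br[Mg]CC1OCCO1 | starting material
3 | 1-(1,3-dioxolan-2-ylmethyl)-3-ethoxycyclopent-2-en-1-ol (racemic, not isolated) | CCOC1=CC(O)(CC2OCCO2)CC1 | intermediate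
4 | 3-(1,3-dioxolan-2-ylmethyl)cyclopent-2-en-1-one | O=C1C=C(CC2OCCO2)CC1 | intermediate
5 | but-2-yn-1-ol | CC#CCO | starting material
6 | but-2-ynal | CC#CC=O | intermediate
7 | trimethylaluminium | C[Al](C)C | starting material
8 | {[(3R)-3-(1,3-dioxolan-2-ylmethyl)-3-methylcyclopent-1-en-1-yl]oxy}dimethylalumane (not isolated) | C[Al](C)OC1=C[C@@](C)(CC2OCCO2)CC1 | intermediate
9 | (2S,3R)-3-(1,3-dioxolan-2-ylmethyl)-2-[(1R)-1-hydroxybut-2-yn-1-yl]-3-methylcyclopentan-1-one | O[C@@H](C#CC)[C@H]1C(=O)CC[C@]1(C)CC2OCCO2 | intermediate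
10 | (2S,3R)-3-(1,3-dioxolan-2-ylmethyl)-3-methyl-2-[(1R)-1-(triethylsilyloxy)but-2-yn-1-yl]cyclopentan-1-one | CC[Si](CC)(CC)O[C@@H](C#CC)[C@H]1C(=O)CC[C@]1(C)CC2OCCO2 | intermediate
11 | (1R,2S,3R)-3-(1,3-dioxolan-2-ylmethyl)-3-methyl-1-(propan-2-yl)-2-[(1R)-1-(triethylsilyloxy)but-2-yn-1-yl]cyclopentan-1-ol | CC[Si](CC)(CC)O[C@@H](C#CC)[C@H]1[C@](O)(C(C)C)CC[C@]1(C)CC2OCCO2 | intermediate
12 | (1R,2S,3R)-3-(1,3-dioxolan-2-ylmethyl)-2-[(1R)-1-hydroxybut-2-yn-1-yl]-3-methyl-1-(propan-2-yl)cyclopentan-1-ol | O[C@@H](C#CC)[C@H]1[C@](O)(C(C)C)CC[C@]1(C)CC2OCCO2 | intermediate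
13 | sodium cyclic vinylalanate (O6–Al–C8 five-membered ring, C4–OH drawn un-ionised, not isolated) | CC1=C[C@H](O[Al-]1(OCCOC)OCCOC)[C@H]2[C@](O)(C(C)C)CC[C@]2(C)CC3OCCO3.[Na+] | intermediate
14 | (1R,2S,3R)-3-(1,3-dioxolan-2-ylmethyl)-2-[(1R,2Z)-1-hydroxy-3-iodobut-2-en-1-yl]-3-methyl-1-(propan-2-yl)cyclopentan-1-ol | O[C@@H](/C=C(/C)I)[C@H]1[C@](O)(C(C)C)CC[C@]1(C)CC2OCCO2 | intermediate
15 | 4-methoxybenzoyl chloride | COc1ccc(cc1)C(Cl)=O | starting material
16 | (1R,2Z)-1-[(1S,2R,5R)-5-(1,3-dioxolan-2-ylmethyl)-2-hydroxy-5-methyl-2-(propan-2-yl)cyclopentyl]-3-iodobut-2-en-1-yl 4-methoxybenzoate | COc1ccc(cc1)C(=O)O[C@@H](/C=C(/C)I)[C@H]1[C@](O)(C(C)C)CC[C@]1(C)CC2OCCO2 | intermediate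
17 | (1R,2Z)-1-[(1S,2R,5R)-2-hydroxy-5-methyl-5-(2-oxoethyl)-2-(propan-2-yl)cyclopentyl]-3-iodobut-2-en-1-yl 4-methoxybenzoate | COc1ccc(cc1)C(=O)O[C@@H](/C=C(/C)I)[C@H]1[C@](O)(C(C)C)CC[C@]1(C)CC=O | intermediate
18 | C8 alkenylchromium(III) dichloride of 17 (not isolated) | COc1ccc(cc1)C(=O)O[C@@H](/C=C(/C)[Cr](Cl)Cl)[C@H]1[C@](O)(C(C)C)CC[C@]1(C)CC=O | intermediate
19 | (3R,3aS,4S,8aR)-3,7-dihydroxy-6,8a-dimethyl-3-(propan-2-yl)-1,2,3,3a,4,7,8,8a-octahydroazulen-4-yl 4-methoxybenzoate (C9 epimers) | COc1ccc(cc1)C(=O)O[C@H]2C=C(C)C(O)C[C@@]3(C)CC[C@@](O)(C(C)C)[C@H]23 | intermediate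
20 | lancerodiol p-methoxybenzoate | COc1ccc(C(=O)O[C@H]2C=C(C)C(=O)C[C@@]3(C)CC[C@@](O)(C(C)C)[C@H]23)cc1 | target

**Totals**
Total step count: 11.
Longest linear sequence: 10 steps (steps 1 and 3–11, from 3-ethoxycyclopent-2-en-1-one).

**Steps most likely to fail**

1. **Step 3.**
   - Risk: the slim alkynyl group may discriminate only weakly between the two chair orientations of the aldehyde, so control at C6 is lost, and residual Me3Al competes for the ynal.
   - Fallback: C6 is set by reagent control instead of by the aldol transition state. The fallback sets out from 12, which steps 4–6 deliver without separation from material that is not uniform at C6, and it comes back to 12. Activated MnO2 in CH2Cl2 oxidises only the propargylic C6 carbinol and gives the β-hydroxy ynone F1, in which C6 is no longer stereogenic. Base-free asymmetric transfer hydrogenation with the preformed (R,R)-TsDPEN–Ru(p-cymene) catalyst in 2-propanol reduces only the ynone carbonyl. By analogy with simple alkyl alkynyl ketones it should return the (6R)-propargylic alcohol 12. The neutral medium is chosen to spare the ynone from retro-aldol ring opening, oxa-Michael closure and C5 epimerisation.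

2. **Step 5.**
   - Risk: the hindered ketone may enolise and then lose the silyloxy group, the secondary Grignard reagent may reduce it by β-hydride transfer, or facial selectivity may erode.
   - Fallback: a smaller, less basic sp2 nucleophile without a transferable β-hydride is used, and the isopropyl group is completed later. The fallback sets out from 10 and comes back at 14. Isopropenylmagnesium bromide/CeCl3 in THF at −78 °C adds anti to the C5 side chain and gives the isopropenyl carbinol F2. TBAF then gives the enyne diol F3, and Red-Al followed by iodine, as in step 7, gives the iodoalkenyl isopropenyl diol F4. Diimide (2-nitrobenzenesulfonyl hydrazide, Et3N) saturates the 1,1-disubstituted alkene and leaves the trisubstituted iodoalkene, which gives 14. Saturation is done before step 9 so that no tertiary allylic alcohol meets aqueous acid.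

3. **Step 10.**
   - Risk: the alkenylchromium species may be protonated, the alkenylmetal may expel the allylic anisoate, or intermolecular coupling may outrun closure of the seven-membered ring.
   - Fallback: the ring is closed at C7=C8 by ring-closing metathesis instead of at C8–C9. The fallback sets out from 12 and comes back at 19. Red-Al reduction of 12 with a water quench in place of iodine gives the (E)-propenyl diol F5. Acylation with 15 (Et3N, DMAP) gives the anisoate F6, and 1 M aq HCl/THF gives the aldehyde F7. Isopropenylmagnesium bromide (2.2 equiv, THF, −78 °C) adds to the aldehyde in preference to the aryl ester and gives the dienol F8. A second-generation ruthenium benzylidene (Grubbs II) catalyst in refluxing CH2Cl2 at high dilution then closes the trisubstituted C7=C8 alkene, helped by the free allylic hydroxyl, and gives 19.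

**Further compounds**
F1 | step 3 | 1-[(1R,2R,5R)-5-(1,3-dioxolan-2-ylmethyl)-2-hydroxy-5-methyl-2-(propan-2-yl)cyclopentyl]but-2-yn-1-one (C6 ynone of 12) | CC#CC(=O)[C@H]1[C@](O)(C(C)C)CC[C@]1(C)CC2OCCO2
F2 | step 5 | isopropenyl analogue of 11 (C4 prop-1-en-2-yl carbinol, C6 TES ether) | CC[Si](CC)(CC)O[C@@H](C#CC)[C@H]1[C@](O)(C(C)=C)CC[C@]1(C)CC2OCCO2
F3 | step 5 | isopropenyl analogue of 12 (enyne diol) | O[C@@H](C#CC)[C@H]1[C@](O)(C(C)=C)CC[C@]1(C)CC2OCCO2
F4 | step 5 | isopropenyl analogue of 14 ((Z)-iodoalkenyl diol) | O[C@@H](/C=C(/C)I)[C@H]1[C@](O)(C(C)=C)CC[C@]1(C)CC2OCCO2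
F5 | step 10 | (E)-propenyl diol (C7=C8 E-alkene in place of the alkyne of 12) | O[C@@H](/C=C/C)[C@H]1[C@](O)(C(C)C)CC[C@]1(C)CC2OCCO2
F6 | step 10 | C6 4-methoxybenzoate of F5 | COc1ccc(cc1)C(=O)O[C@@H](/C=C/C)[C@H]1[C@](O)(C(C)C)CC[C@]1(C)CC2OCCO2
F7 | step 10 | C9 aldehyde from F6 | COc1ccc(cc1)C(=O)O[C@@H](/C=C/C)[C@H]1[C@](O)(C(C)C)CC[C@]1(C)CC=O
F8 | step 10 | C9 isopropenyl carbinol from F7 (C9 epimers, metathesis precursor) | COc1ccc(cc1)C(=O)O[C@@H](/C=C/C)[C@H]1[C@](O)(C(C)C)CC[C@]1(C)CC(O)C(C)=C
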